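Atom numbering used throughout: ring carbons C1 (carries the exocyclic methylene C15), C2, C3, C4=C5 (methyl on C5), C6, C7, C8, C9; C16 is the ester carbon on C9; the side chain on C8 is C10(CH2OAc)=C11–C12=C13–C14(CH3)2OH.

## Analysis of the target

Target 29 is built on a nine-membered carbocycle (C1–C9) that holds an (E)-trisubstituted C4=C5 alkene and an exocyclic methylene on C1. Two contiguous stereocentres, (S)-C8 and (R)-C9, place the C16 methyl ester and the C10 side chain trans to each other on the ring. The C9 hydrogen is α to the ester and allylic to C1=C15, so base can epimerise C9 or draw the methylene into conjugation. The side chain is a (Z)-trisubstituted C10=C11 alkene (C12 trans to C8) conjugated with the (E)-C12=C13 alkene; it ends in a tertiary dienylic alcohol that ionises easily under acid and it carries a primary allylic acetate. Once that acetate oxygen is a free hydroxyl it sits δ to the ester carbonyl, so a late intermediate with both groups unprotected can lactonise. Three things make the synthesis hard: an (E)-cyclononene is strained and awkward to close from an open chain, the C8–C9 bond is the most hindered bond of the molecule, and the C10=C11 geometry has to be set together with the two stereocentres. The strategy rests on the unit O=C16–C9–C8–C10=C11, a γ,δ-unsaturated carbonyl compound and hence a Claisen retron across C8–C9. Its allylic ester precursor carries the ester oxygen on C11, and because C9 and C8 are already joined through C1–C7, that ester is a thirteen-membered lactone whose [3,3] shift contracts it to the nine-membered ring.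

## Retrosynthetic reasoning

**29 ⇒ 28 ⇒ 27 ⇒ 26.** The primary acetate is removed first in the retrosynthetic direction, because it is the most base-labile group and the tertiary hydroxyl of 28 does not compete for acylation. The C12=C13 alkene is then traced through vinylsilane 27 back to the alkyne of 26. An alkyne at this position is a masked (E)-alkene that is opened by trans-hydrosilylation and protodesilylation. It also serves the key step: with a C12=C13 alkene in place, C11 would be doubly allylic and a second [3,3] path (C9 to C13) would open, and the dienylic tertiary alcohol would have to survive many more steps.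

**26 ⇒ 25 ⇒ 22 (key disconnection).** The C8–C9 bond is cut. Nowhere else does one cut remove the ring, both stereocentres and the C10=C11 geometry together. The forward reaction is the rearrangement of silyl ketene acetal 23, made from lactone 22, to silyl ester 24 and acid 25. It must pass through one chair in which C1, C7 and the alkynyl group are pseudo-equatorial. That calls for the ketene acetal geometry with C1 cis to the silyloxy group, which the enolisation medium must enforce, an (E)-C8=C10 alkene, and a single configuration (S) at C11.

**22 ⇒ 21 ⇒ 20 ⇒ 19 ⇒ 18.** The lactone C16–O bond is cut to seco acid 20, activated in the forward sense as mixed anhydride 21. A thirteen-membered ring with three trigonal segments is far easier to close than a nine-membered one. The acid comes from the primary alcohol of diol 18 by oxidation at C16 through aldehyde 19, which has to leave the C11 carbinol untouched.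

**18 ⇒ 15 + 17.** The C11–C12 bond is cut between enal 15 and alkyne 17. A catalytic enantioselective alkynylation sets C11, the only stereocentre that has to be made before the key step. The tertiary hydroxyl of 16 is capped as the silyl ether 17 so that it is inert to every later base.

**15 ⇒ 14 ⇒ 13 ⇒ 12 ⇒ 11 ⇒ 9 ⇒ 7 + 8.** The enal is reached by adjusting the oxidation level of enoate 13, itself the silyl ether of alcohol 12. The trisubstituted C8=C10 alkene with its oxygenated one-carbon branch is the signature of a Baylis–Hillman adduct (9, from aldehyde 7 and acrylate 8) after allylic transposition of its acetate (10 to 11). The transposition is under thermodynamic control and delivers the geometry the chair needs (C7 trans to C11).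

**7 ⇒ 6 ⇒ 5 ⇒ 2 + 3 (via 4), 2 ⇒ 1.** The C8 aldehyde is the cleavage product of a terminal epoxide (6). The C2–C3 bond is cut between the allylic chloride 2 and the dianion 4 of 3, which supplies C16, C9, C1, C15 and C2 in one piece. The chain end is marked as an epoxide on 1, before the coupling. In 1 the allylic chloride deactivates the neighbouring alkene, whereas after the coupling the chain would hold two trisubstituted alkenes of nearly equal reactivity. The (E)-C4=C5 alkene is carried in unchanged from 1.

## Alternatives that were turned down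

Alternative 1: anionic oxy-Cope ring expansion.
- Disconnection: the C2–C3 ring bond is cut, and the nine-membered enol triflate A1 is traced to cyclopentanol A2, in which C5–C9 is a ring bond and C5 and C9 carry cis alkenyl groups.
- Forward key step: the potassium alkoxide of A2 undergoes the [3,3] shift and the enolate is trapped as A1. Carbonylation of A1 would then supply C16, and protodesilylation of its allylsilane would reveal the methylene.
- For: the ring expansion is unimolecular and strongly driven, needs no high dilution, and C8 is in place beforehand. On ring formation it is as strong as or stronger than a macrolactonisation followed by contraction.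
- Against:
  - The (E)-C4=C5 geometry has to be created in the key step. A cis-dialkenyl cyclopentane reaches the necessary chair only if the ring spans an axial and an equatorial position, and the boat or the other chair gives the (Z)-alkene.
  - C9 is not set in the key step but later, by protonation of the allylsilane on a flexible ring.
  - The quaternary C5 and C9 centres of A2 are built stereoselectively only to be destroyed.
  - The tetrasubstituted triflate of A1 is a hindered carbonylation substrate.
- Comparison: the chosen route inherits C4=C5 from 1 and fixes C8 and C9 in one transition state.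

Alternative 2: Nozaki–Hiyama–Kishi closure at C1–C2.
- Disconnection: the C1–C2 bond is cut, and the ring alcohol A3 is traced to the open-chain iodo aldehyde A4.
- Forward key step: CrCl2 and a catalytic amount of NiCl2 turn the alkenyl iodide of A4 into an alkenylchromium species, which adds to the C2 aldehyde and closes the ring as A3.
- For: the route is convergent and mild, the complete dienol side chain can be carried (no alkyne mask), the methylene arises directly, and C8/C9 can be set by acyclic chemistry. On convergence and on the simplicity of the end game it is stronger than the chosen route.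
- Against:
  - A nine-membered ring containing an (E)-alkene is closed directly from an open chain, with entropy and transannular strain against it.
  - A3 carries a superfluous C2 hydroxyl (as epimers), and its removal at an allylic position risks moving the methylene.
  - The C2 aldehyde of A4 is β,γ-unsaturated and the C9–H of A4 is acidic.
- Comparison: the chosen strategy offers a ring closure at the easy thirteen-membered size, no redundant oxygen, and stereocentres that are created as the ring forms.

Alternative 3: Grob fragmentation of a hydrindane.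
- Disconnection: a temporary C1–C5 bond is added, so that cyclononenone A5 comes from the bicyclic hydroxy tosylate A6.
- Forward key step: the C1 alkoxide of A6 fragments; C1–C5 breaks, C4=C5 forms as the tosylate leaves, and A5 is revealed.
- For: the alkene geometry is stereospecific from a rigid bicycle (tosylate cis to the angular methyl gives E), the absolute configuration comes from a proline-catalysed annulation, and no dilution is needed. On control of C4=C5 and on the ring-forming event itself it is as strong as or stronger than the chosen route.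
- Against:
  - Many steps are needed to place the C8 side chain, the trans C9 carbinol carbon, the C1 hydroxyl and the C4 tosylate on A6.
  - After A5, a hindered, enolisable ketone next to C9 has to be methylenated, C16 has to be raised to the ester, and the base-exposed side chain has to be finished.
- Comparison: the chosen route is shorter and makes ring, C8, C9 and C10=C11 in one step from a precursor assembled from cheap acyclic pieces.

Key step: step 15

Assumption: (S,S)-ProPhenol is written in step 12 as the ligand enantiomer that directs the alkynyl group to the Si face of the aldehyde, by analogy with the facial sense of this ligand in zinc alkynylations of other aldehydes; if the facial sense on this α-branched enal is the opposite, the (R,R)-ligand is used instead, and the C11 configuration of 18 would be confirmed through its Mosher esters.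

## Route

Step 1
Reactants: 1 geranyl chloride
Product: 2 6,7-epoxygeranyl chloride (racemic at the oxirane carbon)
Conditions: mCPBA (1.05 equiv), NaHCO3, CH2Cl2, 0 °C
Reagents that add atoms: 3-chloroperoxybenzoic acid, O=C(OO)c1cccc(Cl)c1
Why: Peracid epoxidation is electrophilic, so the isopropylidene alkene reacts in preference to the alkene deactivated by the allylic chloride (Prilezhaev epoxidation); the oxirane centre is racemic, which does not matter because that carbon becomes the C8 aldehyde.

Step 2
Reactants: 3 3-methylbut-3-en-1-ol; 2 6,7-epoxygeranyl chloride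
Product: 5 epoxy alcohol rac-(6E)-9-(3,3-dimethyloxiran-2-yl)-7-methyl-3-methylidenenon-6-en-1-ol, via dilithio dianion 4 (not isolated)
Conditions: 3, n-BuLi (2.1 equiv), TMEDA, Et2O, 0 °C → rt; then 2, THF, −78 → −30 °C
Reagents that add atoms: none
Why: Allylic lithiation of the alkoxide of 3 gives a symmetrical allyl anion that displaces the primary allylic chloride by SN2 at low temperature, much faster than it can open the trisubstituted epoxide (alkylation of an alcohol dianion); the (E)-alkene is not touched.

Step 3
Reactants: 5 epoxy alcohol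
Product: 6 epoxy pivalate rac-(6E)-9-(3,3-dimethyloxiran-2-yl)-7-methyl-3-methylidenenon-6-en-1-yl 2,2-dimethylpropanoate
Conditions: PivCl, Et3N, DMAP (cat.), CH2Cl2, 0 °C
Reagents that add atoms: pivaloyl chloride, CC(C)(C)C(Cl)=O
Why: Standard acylation of the primary alcohol; the pivalate survives the later acetate methanolysis and is removed without an extra step in the hydride reduction of step 9.

Step 4
Reactants: 6 epoxy pivalate
Product: 7 aldehyde (6E)-7-methyl-3-methylidene-10-oxodec-6-en-1-yl 2,2-dimethylpropanoate
Conditions: H5IO6, THF/Et2O, 0 °C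
Reagents that add atoms: none
Why: Periodic acid hydrates the epoxide and cleaves the glycol in the same flask (Malaprade-type cleavage), releasing the C8 aldehyde and acetone; the alkenes and the pivalate are inert.

Step 5
Reactants: 7 aldehyde; 8 methyl acrylate
Product: 9 Baylis–Hillman adduct rac-methyl (6E)-12-(2,2-dimethylpropanoyloxy)-3-hydroxy-6-methyl-2,10-dimethylidenedodec-6-enoate
Conditions: 8 (3 equiv), DABCO (1 equiv), 1,4-dioxane/H2O (1:1), rt
Reagents that add atoms: none
Why: Morita–Baylis–Hillman reaction of an unbranched aliphatic aldehyde joins C8 to C10 and brings in C11 and the future CH2O carbon; the C8 carbinol centre is racemic and is removed in step 6.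

Step 6
Reactants: 9 Baylis–Hillman adduct
Product: 11 methyl (2E,6E)-2-(acetoxymethyl)-12-(2,2-dimethylpropanoyloxy)-6-methyl-10-methylidenedodeca-2,6-dienoate, via secondary acetate 10 (not isolated)
Conditions: Ac2O, Et3N, DMAP (cat.), THF, 0 °C → rt; then DABCO (1 equiv), 60 °C
Reagents that add atoms: acetic anhydride, CC(=O)OC(C)=O
Why: Acetylation followed by the DABCO-mediated allylic transposition of Baylis–Hillman acetates, in which SN2' addition of the amine expels acetate and the acetate returns at the primary carbon; the process is reversible and under thermodynamic control, and gives the conjugated trisubstituted (E)-enoate with C7 trans to the ester carbon C11, the geometry the later chair needs.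

Step 7
Reactants: 11 rearranged acetate
Product: 12 methyl (2E,6E)-12-(2,2-dimethylpropanoyloxy)-2-(hydroxymethyl)-6-methyl-10-methylidenedodeca-2,6-dienoate
Conditions: K2CO3 (0.2 equiv), MeOH, 0 °C
Reagents that add atoms: none
Why: Transesterification removes the unhindered primary acetate much faster than the pivalate, and the methyl ester is degenerate in methanol.

Step 8
Reactants: 12 allylic alcohol
Product: 13 methyl (2E,6E)-2-{[(tert-butyldimethylsilyl)oxy]methyl}-12-(2,2-dimethylpropanoyloxy)-6-methyl-10-methylidenedodeca-2,6-dienoate
Conditions: TBSCl, imidazole, DMF, 0 °C → rt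
Reagents that add atoms: tert-butyldimethylsilyl chloride, CC(C)(C)[Si](C)(C)Cl
Why: Standard silylation of a primary allylic alcohol; the silyl ether withstands every base used up to the final fluoride step.

Step 9
Reactants: 13 silyl ether ester
Product: 14 diol (2Z,6E)-2-{[(tert-butyldimethylsilyl)oxy]methyl}-6-methyl-10-methylidenedodeca-2,6-diene-1,12-diol
Conditions: iBu2AlH (5 equiv), CH2Cl2, −78 → 0 °C; aq. potassium sodium tartrate
Reagents that add atoms: none
Why: The aluminium hydride reduces the enoate 1,2 to the allylic alcohol and cleaves the pivalate in the same operation; the alkene geometry is unchanged (the descriptor changes to Z only because the priorities at C10 change).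

Step 10
Reactants: 14 diol
Product: 15 enal (2E,6E)-2-{[(tert-butyldimethylsilyl)oxy]methyl}-12-hydroxy-6-methyl-10-methylidenedodeca-2,6-dienal
Conditions: MnO2 (excess), CH2Cl2, rt
Reagents that add atoms: none
Why: MnO2 oxidises only the allylic alcohol and leaves the homoallylic C16 hydroxyl; the enal formed is the thermodynamically preferred geometry, so C7 stays trans to C11.

Step 11
Reactants: 16 2-methylbut-3-yn-2-ol
Product: 17 triethyl[(2-methylbut-3-yn-2-yl)oxy]silane
Conditions: Et3SiOTf, 2,6-lutidine, CH2Cl2, 0 °C
Reagents that add atoms: triethylsilyl trifluoromethanesulfonate, CC[Si](CC)(CC)OS(=O)(=O)C(F)(F)F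
Why: Silyl triflates silylate tertiary alcohols reliably; the capped hydroxyl no longer consumes base or zinc reagent in later steps.

Step 12
Reactants: 15 enal; 17 silyl-protected alkyne
Product: 18 diol (6E,10E,12S)-11-{[(tert-butyldimethylsilyl)oxy]methyl}-7,15-dimethyl-3-methylidene-15-[(triethylsilyl)oxy]hexadeca-6,10-dien-13-yne-1,12-diol
Conditions: 17 (3 equiv), Me2Zn (4 equiv), (S,S)-ProPhenol (20 mol%), Ph3PO (40 mol%), toluene, 0 °C
Reagents that add atoms: none
Why: Zinc–ProPhenol-catalysed asymmetric alkynylation, a method suited to α-substituted enals: the dinuclear zinc alkoxide holds the enal and the zinc acetylide of 17 in one chiral pocket and delivers the alkynyl group to the Si face of C11, setting (S)-C11 by catalyst control. One extra equivalent of Me2Zn masks the C16 hydroxyl as its methylzinc alkoxide.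

Step 13
Reactants: 18 diol
Product: 20 seco acid (6E,10E,12S)-11-{[(tert-butyldimethylsilyl)oxy]methyl}-12-hydroxy-7,15-dimethyl-3-methylidene-15-[(triethylsilyl)oxy]hexadeca-6,10-dien-13-ynoic acid, via hydroxy aldehyde 19 (not isolated)
Conditions: TEMPO (0.2 equiv), PhI(OAc)2 (1.2 equiv), CH2Cl2, rt; then t-BuOH, 2-methyl-2-butene, NaClO2, NaH2PO4, H2O, 0 °C
Reagents that add atoms: sodium chlorite, [Na+].[O-]Cl=O
Why: The oxoammonium oxidation is sterically selective for the primary C16 alcohol over the hindered C11 carbinol, and the β,γ-unsaturated aldehyde 19 is taken on at once by Pinnick oxidation, so the C1 methylene has little time to move into conjugation.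

Step 14
Reactants: 20 seco acid
Product: 22 lactone (7E,11E,13S)-12-{[(tert-butyldimethylsilyl)oxy]methyl}-8-methyl-4-methylidene-13-{3-methyl-3-[(triethylsilyl)oxy]but-1-yn-1-yl}-1-oxacyclotrideca-7,11-dien-2-one, via mixed anhydride 21 (not isolated)
Conditions: 2,4,6-Cl3C6H2COCl, Et3N, THF, rt; then slow addition to DMAP, toluene, 60 °C (about 2 mM)
Reagents that add atoms: none
Why: Yamaguchi macrolactonisation; C11 carries the only free hydroxyl, and the thirteen-membered ring with two (E)-alkenes and a transoid ester is nearly strain-free, so closure at high dilution should outrun oligomerisation.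

Step 15
Reactants: 22 lactone
Product: 25 (1R,2S,5E)-2-[(2Z)-1-{[tert-butyl(dimethyl)silyl]oxy}-6-methyl-6-[(triethylsilyl)oxy]hept-2-en-4-yn-2-yl]-5-methyl-9-methylidenecyclonon-5-ene-1-carboxylic acid, via silyl ketene acetal 23 (not isolated), via trimethylsilyl ester 24 (not isolated)
Conditions: LiN(iPr)2 (1.5 equiv), THF–DMPU (3:1), −78 °C; Me3SiCl–Et3N, −78 °C → rt, then 60 °C; 5% citric acid
Reagents that add atoms: none
Why: LiN(iPr)2 in THF–DMPU removes the doubly activated C9–H and Me3SiCl traps the enolate as ketene acetal 23 with C1 cis to the silyloxy group; in THF alone the kinetic preference of acyclic esters would put C1 cis to the ring oxygen, hence the dipolar cosolvent. On warming, 23 undergoes the concerted [3,3] shift of the Ireland–Claisen rearrangement: C8–C9 forms as O–C11 breaks, giving silyl ester 24, which is hydrolysed to 25 on work-up. The closest known reaction type is the ester enolate Claisen ring contraction of macrolactone silyl ketene acetals to carbocycles. The nine-membered ring closes transannularly inside a six-atom chair array, by contraction of the thirteen-membered ring by four atoms (C16, O, C11 and C10 leave the ring), so no medium ring is closed from an open chain. C8 is controlled by C11: with the alkynyl group pseudo-equatorial, C9 bonds to the alkene face from which the C11–O bond departs, which gives (S)-C8 and places C12 trans to C8 on the new C10=C11 bond. C9 is controlled by the ketene acetal geometry and the (E)-C8=C10 alkene: with C1 and C7 both pseudo-equatorial the chair gives the trans ring relationship, (R)-C9. The step needs chair over boat and the equatorial-alkynyl chair; the E,E arrangement of the two reacting π bonds (as in transannular Cope rearrangements of medium-ring E,E-1,5-dienes) and the 1,3-diaxial clash of an axial alkynyl group with the silyloxy group favour both, and a propargylic shift through the alkyne is not expected to compete because it would need bonding at C13, which is shielded by the CMe2OSiEt3 group. Leakage through the axial-alkynyl chair would give a diastereomer (the C10=C11 geometric isomer with both ring centres inverted) and not the enantiomer, so the enantiopurity of 22 is carried into 25.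

Step 16
Reactants: 25 acid
Product: 26 methyl (1R,2S,5E)-2-[(2Z)-1-{[tert-butyl(dimethyl)silyl]oxy}-6-methyl-6-[(triethylsilyl)oxy]hept-2-en-4-yn-2-yl]-5-methyl-9-methylidenecyclonon-5-ene-1-carboxylate
Conditions: Me3SiCHN2, toluene/MeOH (4:1), 0 °C
Reagents that add atoms: trimethylsilyldiazomethane, C[Si](C)(C)C=[N+]=[N-]
Why: Methylation by a diazomethane equivalent is neutral, so the epimerisable C9 and the deconjugated methylene are not exposed to base.

Step 17
Reactants: 26 enyne ester
Product: 28 methyl (1R,2S,5E)-2-[(2Z,4E)-1,6-dihydroxy-6-methylhepta-2,4-dien-2-yl]-5-methyl-9-methylidenecyclonon-5-ene-1-carboxylate, via vinylsilane 27 (not isolated)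
Conditions: (EtO)3SiH (1.3 equiv), [Cp*Ru(MeCN)3]PF6 (5 mol%), CH2Cl2, 0 °C → rt; then CuI (0.2 equiv), Bu4NF (6 equiv), THF, 0 °C
Reagents that add atoms: none
Why: The cationic ruthenium catalyst adds H and Si trans across the alkyne and leaves alkenes alone (trans-hydrosilylation, known for 1,3-enynes); fluoride then replaces silicon by hydrogen with retention, giving the (E)-C12=C13 alkene, and removes both silyl ethers in the same flask. A C13-silyl regioisomer of 27 would converge on the same diene.

Step 18
Reactants: 28 diol
Product: 29 methyl (1R,2S,5E)-2-[(2Z,4E)-1-(acetyloxy)-6-hydroxy-6-methylhepta-2,4-dien-2-yl]-5-methyl-9-methylidenecyclonon-5-ene-1-carboxylate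
Conditions: Ac2O (1.2 equiv), pyridine, DMAP (cat.), CH2Cl2, 0 °C
Reagents that add atoms: acetic anhydride, CC(=O)OC(C)=O
Why: The primary allylic hydroxyl is acylated, while the tertiary alcohol does not react under these conditions; mild amine base at 0 °C should leave C9 untouched, and fast acylation removes the hydroxyl before it can close onto the ester.

## Compound list

1 | geranyl chloride, (2E)-1-chloro-3,7-dimethylocta-2,6-diene | CC(C)=CCC/C(C)=C/CCl | starting material
2 | 6,7-epoxygeranyl chloride, rac-3-[(3E)-5-chloro-3-methylpent-3-en-1-yl]-2,2-dimethyloxirane | CC1(C)OC1CC/C(C)=C/CCl | intermediate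
3 | 3-methylbut-3-en-1-ol | C=C(C)CCO | starting material
4 | dilithio dianion of 3, lithium 3-(lithiomethyl)but-3-en-1-olate | [Li]CC(=C)CCO[Li] | intermediate
5 | rac-(6E)-9-(3,3-dimethyloxiran-2-yl)-7-methyl-3-methylidenenon-6-en-1-ol | OCCC(=C)CC/C=C(\C)CCC1OC1(C)C | intermediate
6 | rac-(6E)-9-(3,3-dimethyloxiran-2-yl)-7-methyl-3-methylidenenon-6-en-1-yl 2,2-dimethylpropanoate | CC(C)(C)C(=O)OCCC(=C)CC/C=C(\C)CCC1OC1(C)C | intermediate
7 | (6E)-7-methyl-3-methylidene-10-oxodec-6-en-1-yl 2,2-dimethylpropanoate | CC(C)(C)C(=O)OCCC(=C)CC/C=C(\C)CCC=O | intermediate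
8 | methyl acrylate | C=CC(=O)OC | starting material
9 | rac-methyl (6E)-12-(2,2-dimethylpropanoyloxy)-3-hydroxy-6-methyl-2,10-dimethylidenedodec-6-enoate | CC(C)(C)C(=O)OCCC(=C)CC/C=C(\C)CCC(O)C(=C)C(=O)OC | intermediate
10 | rac-methyl (6E)-3-acetoxy-12-(2,2-dimethylpropanoyloxy)-6-methyl-2,10-dimethylidenedodec-6-enoate | CC(C)(C)C(=O)OCCC(=C)CC/C=C(\C)CCC(OC(C)=O)C(=C)C(=O)OC | intermediate
11 | methyl (2E,6E)-2-(acetoxymethyl)-12-(2,2-dimethylpropanoyloxy)-6-methyl-10-methylidenedodeca-2,6-dienoate | CC(C)(C)C(=O)OCCC(=C)CC/C=C(\C)CC/C=C(\COC(C)=O)C(=O)OC | intermediate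
12 | methyl (2E,6E)-12-(2,2-dimethylpropanoyloxy)-2-(hydroxymethyl)-6-methyl-10-methylidenedodeca-2,6-dienoate | CC(C)(C)C(=O)OCCC(=C)CC/C=C(\C)CC/C=C(\CO)C(=O)OC | intermediate
13 | methyl (2E,6E)-2-{[(tert-butyldimethylsilyl)oxy]methyl}-12-(2,2-dimethylpropanoyloxy)-6-methyl-10-methylidenedodeca-2,6-dienoate | CC(C)(C)C(=O)OCCC(=C)CC/C=C(\C)CC/C=C(\CO[Si](C)(C)C(C)(C)C)C(=O)OC | intermediate
14 | (2Z,6E)-2-{[(tert-butyldimethylsilyl)oxy]methyl}-6-methyl-10-methylidenedodeca-2,6-diene-1,12-diol | OCCC(=C)CC/C=C(\C)CC/C=C(\CO[Si](C)(C)C(C)(C)C)CO | intermediate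
15 | (2E,6E)-2-{[(tert-butyldimethylsilyl)oxy]methyl}-12-hydroxy-6-methyl-10-methylidenedodeca-2,6-dienal | OCCC(=C)CC/C=C(\C)CC/C=C(\CO[Si](C)(C)C(C)(C)C)C=O | intermediate
16 | 2-methylbut-3-yn-2-ol | CC(C)(O)C#C | starting material
17 | triethyl[(2-methylbut-3-yn-2-yl)oxy]silane | C#CC(C)(C)O[Si](CC)(CC)CC | intermediate
18 | (6E,10E,12S)-11-{[(tert-butyldimethylsilyl)oxy]methyl}-7,15-dimethyl-3-methylidene-15-[(triethylsilyl)oxy]hexadeca-6,10-dien-13-yne-1,12-diol | OCCC(=C)CC/C=C(\C)CC/C=C(\CO[Si](C)(C)C(C)(C)C)[C@H](C#CC(C)(C)O[Si](CC)(CC)CC)O | intermediate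
19 | (6E,10E,12S)-11-{[(tert-butyldimethylsilyl)oxy]methyl}-12-hydroxy-7,15-dimethyl-3-methylidene-15-[(triethylsilyl)oxy]hexadeca-6,10-dien-13-ynal | O=CCC(=C)CC/C=C(\C)CC/C=C(\CO[Si](C)(C)C(C)(C)C)[C@H](C#CC(C)(C)O[Si](CC)(CC)CC)O | intermediate
20 | (6E,10E,12S)-11-{[(tert-butyldimethylsilyl)oxy]methyl}-12-hydroxy-7,15-dimethyl-3-methylidene-15-[(triethylsilyl)oxy]hexadeca-6,10-dien-13-ynoic acid | OC(=O)CC(=C)CC/C=C(\C)CC/C=C(\CO[Si](C)(C)C(C)(C)C)[C@H](C#CC(C)(C)O[Si](CC)(CC)CC)O | intermediate
21 | mixed anhydride of 20 with 2,4,6-trichlorobenzoic acid | O=C(OC(=O)CC(=C)CC/C=C(\C)CC/C=C(\CO[Si](C)(C)C(C)(C)C)[C@H](C#CC(C)(C)O[Si](CC)(CC)CC)O)c1c(Cl)cc(Cl)cc1Cl | intermediate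
22 | (7E,11E,13S)-12-{[(tert-butyldimethylsilyl)oxy]methyl}-8-methyl-4-methylidene-13-{3-methyl-3-[(triethylsilyl)oxy]but-1-yn-1-yl}-1-oxacyclotrideca-7,11-dien-2-one | O=C1CC(=C)CC/C=C(\C)CC/C=C(\CO[Si](C)(C)C(C)(C)C)[C@H](C#CC(C)(C)O[Si](CC)(CC)CC)O1 | intermediate
23 | (2Z,7E,11E,13S)-12-{[(tert-butyldimethylsilyl)oxy]methyl}-8-methyl-4-methylidene-13-{3-methyl-3-[(triethylsilyl)oxy]but-1-yn-1-yl}-2-[(trimethylsilyl)oxy]-1-oxacyclotrideca-2,7,11-triene | C[Si](C)(C)O/C1=C\C(=C)CC/C=C(\C)CC/C=C(\CO[Si](C)(C)C(C)(C)C)[C@H](C#CC(C)(C)O[Si](CC)(CC)CC)O1 | intermediate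
24 | trimethylsilyl ester of 25 | C=C1CC/C=C(\C)CC[C@H](/C(=C/C#CC(C)(C)O[Si](CC)(CC)CC)CO[Si](C)(C)C(C)(C)C)[C@H]1C(=O)O[Si](C)(C)C | intermediate
25 | (1R,2S,5E)-2-[(2Z)-1-{[tert-butyl(dimethyl)silyl]oxy}-6-methyl-6-[(triethylsilyl)oxy]hept-2-en-4-yn-2-yl]-5-methyl-9-methylidenecyclonon-5-ene-1-carboxylic acid | C=C1CC/C=C(\C)CC[C@H](/C(=C/C#CC(C)(C)O[Si](CC)(CC)CC)CO[Si](C)(C)C(C)(C)C)[C@H]1C(=O)O | intermediate
26 | methyl ester of 25 | C=C1CC/C=C(\C)CC[C@H](/C(=C/C#CC(C)(C)O[Si](CC)(CC)CC)CO[Si](C)(C)C(C)(C)C)[C@H]1C(=O)OC | intermediate
27 | methyl (1R,2S,5E)-2-[(2Z,4Z)-1-{[tert-butyl(dimethyl)silyl]oxy}-6-methyl-4-(triethoxysilyl)-6-[(triethylsilyl)oxy]hepta-2,4-dien-2-yl]-5-methyl-9-methylidenecyclonon-5-ene-1-carboxylate | C=C1CC/C=C(\C)CC[C@H](/C(=C/C(=C/C(C)(C)O[Si](CC)(CC)CC)[Si](OCC)(OCC)OCC)CO[Si](C)(C)C(C)(C)C)[C@H]1C(=O)OC | intermediate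
28 | methyl (1R,2S,5E)-2-[(2Z,4E)-1,6-dihydroxy-6-methylhepta-2,4-dien-2-yl]-5-methyl-9-methylidenecyclonon-5-ene-1-carboxylate | C=C1CC/C=C(\C)CC[C@H](/C(=C/C=C/C(C)(C)O)CO)[C@H]1C(=O)OC | intermediate
29 | methyl (1R,2S,5E)-2-[(2Z,4E)-1-(acetyloxy)-6-hydroxy-6-methylhepta-2,4-dien-2-yl]-5-methyl-9-methylidenecyclonon-5-ene-1-carboxylate | C=C1CC/C=C(\C)CC[C@H](/C(=C/C=C/C(C)(C)O)COC(C)=O)[C@H]1C(=O)OC | target

## Step count and least certain steps

Total: 18 steps. Longest linear sequence: 17 steps (steps 1–10 and 12–18 from geranyl chloride 1; step 11 is a one-step side branch).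

**Step 15 (key step).**
- What may go wrong: enolisation that gives a mixture of ketene acetal geometries, or reaction through a boat, both of which lead to the cis C8/C9 relationship (epimer at C9). Strain in the developing (E)-cyclononene may slow the transannular bond formation, so that the ketene acetal is lost by C-silylation or by elimination of the C11 alkoxide. Partial reaction through the axial-alkynyl chair would give the C10=C11 geometric isomer, which would have to be separated at 25 or 26.
- Fallback: set C9 by equilibration instead of by the transition state. Setting out from 22, the rearrangement is run as in step 15 and the C9-epimeric cis acid F1 is methylated with Me3SiCHN2 to the cis methyl ester F2. The ester F2 is then equilibrated at C9 with DBU in toluene through its dienolate. The trans ester, in which the two large ring substituents avoid each other, should be favoured, and because a dienolate is protonated kinetically at the α-carbon the methylene should stay exocyclic if the equilibration is stopped once the C9 composition no longer changes. The route is rejoined at 26.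

**Step 14.**
- What may go wrong: base-promoted migration of the C1 methylene into conjugation at the activated acyl stage (acylpyridinium or vinylketene), and oligomerisation, because the hindered C11 hydroxyl acylates slowly.
- Fallback: activate the alcohol instead of the acid. Setting out from 15, the step 12 protocol with (R,R)-ProPhenol gives the (12R)-diol F3, and the step 13 oxidation gives the (12R)-seco acid F4. A Mitsunobu macrolactonisation of F4 (PPh3, DIAD, toluene, high dilution) closes the ring with inversion at C11 and without an activated acyl species, rejoining the route at 22.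

**Step 12.**
- What may go wrong: low or reversed facial selectivity on the α-branched enal, and interference of the zinc alkoxide of the free C16 hydroxyl with the dinuclear catalyst.
- Fallback: set C11 by reagent-controlled reduction. Setting out from 15, the lithium acetylide of 17 (n-BuLi, THF, −78 °C) gives the racemic diol F5, and MnO2 oxidises only its allylic–propargylic carbinol to the ynone F6. Reduction of F6 with (R)-Alpine-Borane (B-isopinocampheyl-9-borabicyclo[3.3.1]nonane, neat, rt), in which the alkyne acts as the small group, should give the (S)-carbinol and rejoin the route at 18.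

**Step 13.**
- What may go wrong: competing oxidation of the activated C11 carbinol to the ynone, and migration of the C1 methylene into conjugation in aldehyde 19.
- Fallback: protect C11 first. Setting out from 18, Et3SiCl and imidazole give the 1,12-bis(triethylsilyl) ether F7. Swern oxidation converts a primary triethylsilyl ether directly into the aldehyde in the presence of secondary and tertiary silyl ethers, giving the 12-silyloxy aldehyde F8. Pinnick oxidation gives the 12-silyloxy acid F9, and buffered HF·pyridine at 0 °C removes the secondary silyl ether of F9 faster than the tertiary one or the primary TBS ether, rejoining the route at 20.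

**Step 17.**
- What may go wrong: loss of configuration at C9 or migration of the methylene through deprotonation by basic fluoride, closure of the freed primary alkoxide onto the methyl ester to a δ-lactone, and incomplete trans-addition on the conjugated enyne.
- Fallback: run the fluoride step on the carboxylate, which is neither enolisable at C9 under these conditions nor an acyl donor. Setting out from 25, the same hydrosilylation and Bu4NF treatment on the free acid give the dihydroxy acid F10, (1R,2S,5E)-2-[(2Z,4E)-1,6-dihydroxy-6-methylhepta-2,4-dien-2-yl]-5-methyl-9-methylidenecyclonon-5-ene-1-carboxylic acid. Me3SiCHN2 then methylates only the carboxyl group of F10, rejoining the route at 28.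

**Step 2.**
- What may go wrong: opening or base-induced isomerisation of the epoxide by the allyllithium or by residual n-BuLi, and some SN2' coupling.
- Fallback: couple first and mark the chain end afterwards. Setting out from 3 (as dianion 4), alkylation of geranyl bromide F11 gives the coupled dienol F12, (6E)-7,11-dimethyl-3-methylidenedodeca-6,10-dien-1-ol, which is acylated with PivCl to the pivalate F13. NBS in aqueous THF at 0 °C converts the terminal alkene of F13, by the terminal selectivity known for polyprenyl chains, into the bromohydrin F14. Brief K2CO3/MeOH treatment of F14 closes the epoxide, rejoining the route at 6.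

## Further compounds

F1 | step 15 | (1S,2S,5E)-2-[(2Z)-1-{[tert-butyl(dimethyl)silyl]oxy}-6-methyl-6-[(triethylsilyl)oxy]hept-2-en-4-yn-2-yl]-5-methyl-9-methylidenecyclonon-5-ene-1-carboxylic acid | C=C1CC/C=C(\C)CC[C@H](/C(=C/C#CC(C)(C)O[Si](CC)(CC)CC)CO[Si](C)(C)C(C)(C)C)[C@@H]1C(=O)O
F2 | step 15 | methyl ester of F1 | C=C1CC/C=C(\C)CC[C@H](/C(=C/C#CC(C)(C)O[Si](CC)(CC)CC)CO[Si](C)(C)C(C)(C)C)[C@@H]1C(=O)OC
F3 | step 14 | (6E,10E,12R)-11-{[(tert-butyldimethylsilyl)oxy]methyl}-7,15-dimethyl-3-methylidene-15-[(triethylsilyl)oxy]hexadeca-6,10-dien-13-yne-1,12-diol | OCCC(=C)CC/C=C(\C)CC/C=C(\CO[Si](C)(C)C(C)(C)C)[C@@H](C#CC(C)(C)O[Si](CC)(CC)CC)O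
F4 | step 14 | (6E,10E,12R)-11-{[(tert-butyldimethylsilyl)oxy]methyl}-12-hydroxy-7,15-dimethyl-3-methylidene-15-[(triethylsilyl)oxy]hexadeca-6,10-dien-13-ynoic acid | OC(=O)CC(=C)CC/C=C(\C)CC/C=C(\CO[Si](C)(C)C(C)(C)C)[C@@H](C#CC(C)(C)O[Si](CC)(CC)CC)O
F5 | step 12 | rac-(6E,10E)-11-{[(tert-butyldimethylsilyl)oxy]methyl}-7,15-dimethyl-3-methylidene-15-[(triethylsilyl)oxy]hexadeca-6,10-dien-13-yne-1,12-diol | OCCC(=C)CC/C=C(\C)CC/C=C(\CO[Si](C)(C)C(C)(C)C)C(O)C#CC(C)(C)O[Si](CC)(CC)CC
F6 | step 12 | (6E,10E)-11-{[(tert-butyldimethylsilyl)oxy]methyl}-1-hydroxy-7,15-dimethyl-3-methylidene-15-[(triethylsilyl)oxy]hexadeca-6,10-dien-13-yn-12-one | OCCC(=C)CC/C=C(\C)CC/C=C(\CO[Si](C)(C)C(C)(C)C)C(=O)C#CC(C)(C)O[Si](CC)(CC)CC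
F7 | step 13 | 1,12-bis(triethylsilyl) ether of 18 | CC[Si](CC)(CC)OCCC(=C)CC/C=C(\C)CC/C=C(\CO[Si](C)(C)C(C)(C)C)[C@H](C#CC(C)(C)O[Si](CC)(CC)CC)O[Si](CC)(CC)CC
F8 | step 13 | 12-O-triethylsilyl ether of 19 | O=CCC(=C)CC/C=C(\C)CC/C=C(\CO[Si](C)(C)C(C)(C)C)[C@H](C#CC(C)(C)O[Si](CC)(CC)CC)O[Si](CC)(CC)CC
F9 | step 13 | 12-O-triethylsilyl ether of 20 | OC(=O)CC(=C)CC/C=C(\C)CC/C=C(\CO[Si](C)(C)C(C)(C)C)[C@H](C#CC(C)(C)O[Si](CC)(CC)CC)O[Si](CC)(CC)CC
F10 | step 17 | (1R,2S,5E)-2-[(2Z,4E)-1,6-dihydroxy-6-methylhepta-2,4-dien-2-yl]-5-methyl-9-methylidenecyclonon-5-ene-1-carboxylic acid | C=C1CC/C=C(\C)CC[C@H](/C(=C/C=C/C(C)(C)O)CO)[C@H]1C(=O)O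
F11 | step 2 | geranyl bromide, (2E)-1-bromo-3,7-dimethylocta-2,6-diene | CC(C)=CCC/C(C)=C/CBr
F12 | step 2 | (6E)-7,11-dimethyl-3-methylidenedodeca-6,10-dien-1-ol | OCCC(=C)CC/C=C(\C)CCC=C(C)C
F13 | step 2 | (6E)-7,11-dimethyl-3-methylidenedodeca-6,10-dien-1-yl 2,2-dimethylpropanoate | CC(C)(C)C(=O)OCCC(=C)CC/C=C(\C)CCC=C(C)C
F14 | step 2 | rac-(6E)-10-bromo-11-hydroxy-7,11-dimethyl-3-methylidenedodec-6-en-1-yl 2,2-dimethylpropanoate | CC(C)(C)C(=O)OCCC(=C)CC/C=C(\C)CCC(Br)C(C)(C)O
A1 | alternative 1 | nine-membered C9 enol triflate with C15 allylsilane | C[Si](C)(C)C/C1=C(\OS(=O)(=O)C(F)(F)F)[C@@H](/C(=C/C=C/C(C)(C)O[Si](CC)(CC)CC)CO[Si](C)(C)C(C)(C)C)CC/C(C)=C/CC1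
A2 | alternative 1 | cis-1,2-dialkenylcyclopentanol (C5–C9 ring bond, C5 methyl and vinyl, C9 hydroxyl and 3-(trimethylsilyl)prop-1-en-2-yl, C8 side chain) | C=C(C[Si](C)(C)C)[C@@]1(O)[C@@](C)(C=C)CC[C@@H]1/C(=C/C=C/C(C)(C)O[Si](CC)(CC)CC)CO[Si](C)(C)C(C)(C)C
A3 | alternative 2 | nine-membered C2 allylic alcohol (C2 epimers) | C=C1C(O)C/C=C(\C)CC[C@H](/C(=C/C=C/C(C)(C)O[Si](CC)(CC)CC)CO[Si](C)(C)C(C)(C)C)[C@H]1C(=O)OC
A4 | alternative 2 | open-chain C1 alkenyl iodide with C2 aldehyde | C=C(I)[C@H](C(=O)OC)[C@H](CC/C(C)=C/CC=O)/C(=C/C=C/C(C)(C)O[Si](CC)(CC)CC)CO[Si](C)(C)C(C)(C)C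
A5 | alternative 3 | (E)-cyclononenone with C8 and C9 in place | O=C1CC/C=C(\C)CC[C@H](/C(=C/C=C/C(C)(C)O[Si](CC)(CC)CC)CO[Si](C)(C)C(C)(C)C)[C@H]1CO[Si](CC)(CC)CC
A6 | alternative 3 | hydrindane C1 tertiary alcohol with C4 tosylate cis to the C5 methyl | O[C@]12CC[C@@H](OS(=O)(=O)c3ccc(C)cc3)[C@]1(C)CC[C@H](/C(=C/C=C/C(C)(C)O[Si](CC)(CC)CC)CO[Si](C)(C)C(C)(C)C)[C@H]2CO[Si](CC)(CC)CC
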